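**Retrosynthetic overview**
- Feature: in the 2,3-dihydro-1,4-benzodioxine, O1 (on the aryl-bearing C2) is bonded to C8a, which is para to C6, the carbon carrying the propenoic acid. A formyl group at C6 is therefore both the precursor of that chain and the activator for displacing a fluorine at C8a.
- Disconnections: the C6 acrylic acid goes back to CHO plus malonic acid (Doebner). O1–C8a goes back to an intramolecular SNAr of the C2 alkoxide on the fluoride; this closes the dioxane ring, the only ring formed in the route (both benzene rings are bought).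
- The threo (1R,2R) 1-aryl-2-aryloxypropane-1,3-diol that cyclises is cut at its C1–C2 bond (later C2–C3) by an Evans syn-aldol of MOM-vanillin with an N-(aryloxyacetyl)oxazolidinone, which sets both stereocentres at once. O4–C3 comes from a Williamson etherification of 4-fluoro-3-hydroxybenzonitrile.
- The formyl group is carried as the nitrile through the aldol and the hydride cleavage of the auxiliary and is released by DIBAL-H just before ring closure. The phenol is a MOM ether and the primary alcohol a TIPS ether; both fall to acid at the end.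

Key step: step 7

Assumption: (S)-4-benzyl-3-(chloroacetyl)-1,3-oxazolidin-2-one (4) is taken as a purchasable reagent; it is otherwise one N-acylation away from (S)-4-benzyl-1,3-oxazolidin-2-one.

**Route**

Step 1
Reactants: 1 vanillin (4-hydroxy-3-methoxybenzaldehyde)
Product: 2 3-methoxy-4-(methoxymethoxy)benzaldehyde
Conditions: MOMCl, i-Pr2NEt, CH2Cl2, 0 °C → rt
Reagents that add atoms: chloromethyl methyl ether (MOMCl), COCCl
Why: O-alkylation of the phenol with the α-chloro ether (Williamson-type MOM protection) should give an acetal that withstands every basic, hydridic and Lewis-acidic step that follows.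

Step 2
Reactants: 3 4-fluoro-3-hydroxybenzonitrile; 4 (S)-4-benzyl-3-(chloroacetyl)-1,3-oxazolidin-2-one
Product: 5 (4S)-4-benzyl-3-[2-(5-cyano-2-fluorophenoxy)acetyl]-1,3-oxazolidin-2-one
Conditions: K2CO3, DMF, rt
Reagents that add atoms: none
Why: Williamson ether synthesis, in which the electron-poor phenol under carbonate should displace the α-chloride next to the imide carbonyl (SN2) far faster than it can acylate or attack the nitrile-activated C–F of a second molecule at room temperature.

Step 3
Reactants: 5 (4S)-4-benzyl-3-[2-(5-cyano-2-fluorophenoxy)acetyl]-1,3-oxazolidin-2-one; 2 3-methoxy-4-(methoxymethoxy)benzaldehyde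
Product: 8 (4S)-4-benzyl-3-[(2S,3R)-2-(5-cyano-2-fluorophenoxy)-3-hydroxy-3-[3-methoxy-4-(methoxymethoxy)phenyl]propanoyl]-1,3-oxazolidin-2-one, via Z-dibutylboron enolate 6 (not isolated), via dibutylboron aldolate 7 (not isolated)
Conditions: n-Bu2BOTf, i-Pr2NEt, CH2Cl2, 0 °C; then 2, −78 → 0 °C; then pH 7 buffer, MeOH, 30% H2O2, 0 °C
Reagents that add atoms: dibutylboron triflate, CCCCB(CCCC)OS(=O)(=O)C(F)(F)F (its Bu2B unit stays only in 6 and 7)
Why: Evans syn-aldol, in which the Z(O)-boron enolate reacts through a closed Zimmerman–Traxler chair while the (S)-benzyl group of the dipole-opposed auxiliary shields one enolate face, so that the 2,3-syn adduct with C2 S and C3 R (the threo array, both centres set here) should form.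

Step 4
Reactants: 8 (4S)-4-benzyl-3-[(2S,3R)-2-(5-cyano-2-fluorophenoxy)-3-hydroxy-3-[3-methoxy-4-(methoxymethoxy)phenyl]propanoyl]-1,3-oxazolidin-2-one
Product: 9 4-fluoro-3-{[(1R,2R)-1,3-dihydroxy-1-[3-methoxy-4-(methoxymethoxy)phenyl]propan-2-yl]oxy}benzonitrile
Conditions: LiBH4, MeOH (2 equiv), THF, 0 °C
Reagents that add atoms: none
Why: reductive cleavage of the N-acyl oxazolidinone by borohydride attack at the exocyclic carbonyl should give the primary alcohol and free the auxiliary, while the nitrile, the aryl fluoride and both stereocentres are untouched at 0 °C (the descriptor at the ether carbon changes from S to R only through CIP priorities).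

Step 5
Reactants: 9 4-fluoro-3-{[(1R,2R)-1,3-dihydroxy-1-[3-methoxy-4-(methoxymethoxy)phenyl]propan-2-yl]oxy}benzonitrile
Product: 10 4-fluoro-3-{[(1R,2R)-1-hydroxy-1-[3-methoxy-4-(methoxymethoxy)phenyl]-3-[(triisopropylsilyl)oxy]propan-2-yl]oxy}benzonitrile
Conditions: TIPSCl, imidazole, DMF, 0 °C → rt
Reagents that add atoms: chlorotriisopropylsilane (TIPSCl), CC(C)[Si](Cl)(C(C)C)C(C)C
Why: silylation with the bulky chlorosilane should take the primary hydroxyl and leave the hindered secondary benzylic hydroxyl free (steric selection in silyl ether formation).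

Step 6
Reactants: 10 4-fluoro-3-{[(1R,2R)-1-hydroxy-1-[3-methoxy-4-(methoxymethoxy)phenyl]-3-[(triisopropylsilyl)oxy]propan-2-yl]oxy}benzonitrile
Product: 12 4-fluoro-3-{[(1R,2R)-1-hydroxy-1-[3-methoxy-4-(methoxymethoxy)phenyl]-3-[(triisopropylsilyl)oxy]propan-2-yl]oxy}benzaldehyde, via N-aluminio aldimine 11 (not isolated)
Conditions: DIBAL-H (3 equiv), CH2Cl2, −78 → −40 °C; then MeOH, aq. Rochelle salt, rt
Reagents that add atoms: diisobutylaluminium hydride, CC(C)C[AlH]CC(C)C (hydride to the formyl carbon; aluminium only in 11); water, O (formyl oxygen)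
Why: partial reduction of the nitrile with DIBAL-H stops at the N-aluminio aldimine, which should hydrolyse on aqueous work-up to the aldehyde, with silyl ether, MOM acetal and aryl fluoride inert to the reagent.

Step 7
Reactants: 12 4-fluoro-3-{[(1R,2R)-1-hydroxy-1-[3-methoxy-4-(methoxymethoxy)phenyl]-3-[(triisopropylsilyl)oxy]propan-2-yl]oxy}benzaldehyde
Product: 15 (2R,3R)-2-[3-methoxy-4-(methoxymethoxy)phenyl]-3-{[(triisopropylsilyl)oxy]methyl}-2,3-dihydro-1,4-benzodioxine-6-carbaldehyde, via sodium alkoxide 13 (not isolated), via Meisenheimer adduct 14 (not isolated)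
Conditions: NaH (1.2 equiv), THF–DMF (4:1), 0.02 M, 0 °C → rt
Reagents that add atoms: sodium hydride, [Na+].[H-] (sodium only in 13 and 14)
Why: NaH converts the only free hydroxyl into the benzylic alkoxide 13, which adds to the fluorine-bearing carbon para to the formyl group to give the Meisenheimer adduct 14, its charge carried by the ring and the formyl oxygen, and loss of fluoride restores the arene (addition–elimination SNAr). The closest known reaction type is the intramolecular SNAr etherification of fluoroarenes activated by a para carbonyl group, as in alkoxide displacements on 4-fluorobenzaldehyde. The dioxane ring (O1, C2, C3, O4, C4a, C8a) closes by six-membered attack of O1 on the trigonal C8a, formally 6-exo-trig with respect to the C8=C8a bond. No stereocentre is formed or touched: C1 and C2 of the threo chain become C2 and C3, so the (1R,2R) array should give the trans-(2R,3R) ring with aryl and CH2OTIPS both equatorial. Chemoselectivity rests on the substrate, since the primary hydroxyl is silylated, the phenol is a MOM ether, only the C–F carbon is activated (the ether-bearing carbon meta to CHO is inert, so no Smiles-type exchange) and the hydride base brings in no competing nucleophile. High dilution disfavours intermolecular substitution, and the TIPS group is chosen because it resists 1,5-O→O silyl shift to the alkoxide and attack by the fluoride set free.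

Step 8
Reactants: 15 (2R,3R)-2-[3-methoxy-4-(methoxymethoxy)phenyl]-3-{[(triisopropylsilyl)oxy]methyl}-2,3-dihydro-1,4-benzodioxine-6-carbaldehyde; 16 malonic acid
Product: 18 (E)-3-[(2R,3R)-2-[3-methoxy-4-(methoxymethoxy)phenyl]-3-{[(triisopropylsilyl)oxy]methyl}-2,3-dihydro-1,4-benzodioxin-6-yl]prop-2-enoic acid, via arylidenemalonic acid 17 (not isolated)
Conditions: pyridine, piperidine (cat.), 85 °C
Reagents that add atoms: none
Why: Knoevenagel–Doebner condensation, in which amine-catalysed condensation gives the arylidenemalonic acid and decarboxylation in hot pyridine should leave the thermodynamically favoured E-acid; with the phenol masked no quinone methide can form, so C2 and C3 are not at risk under the basic conditions.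

Step 9
Reactants: 18 (E)-3-[(2R,3R)-2-[3-methoxy-4-(methoxymethoxy)phenyl]-3-{[(triisopropylsilyl)oxy]methyl}-2,3-dihydro-1,4-benzodioxin-6-yl]prop-2-enoic acid
Product: 19 (E)-3-[(2R,3R)-2-(4-hydroxy-3-methoxyphenyl)-3-(hydroxymethyl)-2,3-dihydro-1,4-benzodioxin-6-yl]prop-2-enoic acid (CNP0187155.2)
Conditions: 3 M aq. HCl, THF, 40 °C
Reagents that add atoms: none
Why: acid-catalysed hydrolysis should cleave the phenolic MOM acetal and the primary silyl ether in one operation, with water instead of an alcohol as co-solvent so that the carboxylic acid is not esterified, and with the cyclic aryl ether bonds and both stereocentres unaffected.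

**Compound list**
1 | vanillin (4-hydroxy-3-methoxybenzaldehyde) | COc1cc(C=O)ccc1O | starting material
2 | 3-methoxy-4-(methoxymethoxy)benzaldehyde | COCOc1ccc(C=O)cc1OC | intermediate
3 | 4-fluoro-3-hydroxybenzonitrile | N#Cc1ccc(F)c(O)c1 | starting material
4 | (S)-4-benzyl-3-(chloroacetyl)-1,3-oxazolidin-2-one | O=C(CCl)N1[C@@H](Cc2ccccc2)COC1=O | starting material
5 | (4S)-4-benzyl-3-[2-(5-cyano-2-fluorophenoxy)acetyl]-1,3-oxazolidin-2-one | N#Cc1ccc(F)c(OCC(=O)N2[C@@H](Cc3ccccc3)COC2=O)c1 | intermediate
6 | Z-dibutylboron enolate of 5: (4S)-4-benzyl-3-[(Z)-1-[(dibutylboranyl)oxy]-2-(5-cyano-2-fluorophenoxy)ethenyl]-1,3-oxazolidin-2-one | CCCCB(CCCC)O/C(=C\Oc1cc(C#N)ccc1F)N1[C@@H](Cc2ccccc2)COC1=O | intermediate (not isolated)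
7 | dibutylboron aldolate: 8 with its C3 oxygen bound to BBu2 | COCOc1ccc([C@@H](OB(CCCC)CCCC)[C@H](Oc2cc(C#N)ccc2F)C(=O)N2[C@@H](Cc3ccccc3)COC2=O)cc1OC | intermediate (not isolated)
8 | (4S)-4-benzyl-3-[(2S,3R)-2-(5-cyano-2-fluorophenoxy)-3-hydroxy-3-[3-methoxy-4-(methoxymethoxy)phenyl]propanoyl]-1,3-oxazolidin-2-one | COCOc1ccc([C@@H](O)[C@H](Oc2cc(C#N)ccc2F)C(=O)N2[C@@H](Cc3ccccc3)COC2=O)cc1OC | intermediate
9 | 4-fluoro-3-{[(1R,2R)-1,3-dihydroxy-1-[3-methoxy-4-(methoxymethoxy)phenyl]propan-2-yl]oxy}benzonitrile | COCOc1ccc([C@@H](O)[C@H](Oc2cc(C#N)ccc2F)CO)cc1OC | intermediate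
10 | 4-fluoro-3-{[(1R,2R)-1-hydroxy-1-[3-methoxy-4-(methoxymethoxy)phenyl]-3-[(triisopropylsilyl)oxy]propan-2-yl]oxy}benzonitrile | COCOc1ccc([C@@H](O)[C@H](Oc2cc(C#N)ccc2F)CO[Si](C(C)C)(C(C)C)C(C)C)cc1OC | intermediate
11 | N-(diisobutylaluminio) aldimine of 12, with the benzylic oxygen as its diisobutylaluminium alkoxide | COCOc1ccc([C@@H](O[Al](CC(C)C)CC(C)C)[C@H](Oc2cc(C=N[Al](CC(C)C)CC(C)C)ccc2F)CO[Si](C(C)C)(C(C)C)C(C)C)cc1OC | intermediate (not isolated)
12 | 4-fluoro-3-{[(1R,2R)-1-hydroxy-1-[3-methoxy-4-(methoxymethoxy)phenyl]-3-[(triisopropylsilyl)oxy]propan-2-yl]oxy}benzaldehyde | COCOc1ccc([C@@H](O)[C@H](Oc2cc(C=O)ccc2F)CO[Si](C(C)C)(C(C)C)C(C)C)cc1OC | intermediate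
13 | sodium alkoxide of 12 (benzylic oxygen deprotonated) | COCOc1ccc([C@@H]([O-])[C@H](Oc2cc(C=O)ccc2F)CO[Si](C(C)C)(C(C)C)C(C)C)cc1OC.[Na+] | intermediate (not isolated)
14 | Meisenheimer adduct (sodium salt): C8a carries both F and O1, charge on the formyl oxygen; C8a configuration transient and undefined | COCOc1ccc([C@H]2OC3(F)C=CC(=C[O-])C=C3O[C@@H]2CO[Si](C(C)C)(C(C)C)C(C)C)cc1OC.[Na+] | intermediate (not isolated)
15 | (2R,3R)-2-[3-methoxy-4-(methoxymethoxy)phenyl]-3-{[(triisopropylsilyl)oxy]methyl}-2,3-dihydro-1,4-benzodioxine-6-carbaldehyde | COCOc1ccc([C@H]2Oc3ccc(C=O)cc3O[C@@H]2CO[Si](C(C)C)(C(C)C)C(C)C)cc1OC | intermediate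
16 | malonic acid | OC(=O)CC(=O)O | starting material
17 | 2-{[(2R,3R)-2-[3-methoxy-4-(methoxymethoxy)phenyl]-3-{[(triisopropylsilyl)oxy]methyl}-2,3-dihydro-1,4-benzodioxin-6-yl]methylidene}propanedioic acid | COCOc1ccc([C@H]2Oc3ccc(C=C(C(=O)O)C(=O)O)cc3O[C@@H]2CO[Si](C(C)C)(C(C)C)C(C)C)cc1OC | intermediate (not isolated)
18 | (E)-3-[(2R,3R)-2-[3-methoxy-4-(methoxymethoxy)phenyl]-3-{[(triisopropylsilyl)oxy]methyl}-2,3-dihydro-1,4-benzodioxin-6-yl]prop-2-enoic acid | COCOc1ccc([C@H]2Oc3ccc(/C=C/C(=O)O)cc3O[C@@H]2CO[Si](C(C)C)(C(C)C)C(C)C)cc1OC | intermediate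
19 | (E)-3-[(2R,3R)-2-(4-hydroxy-3-methoxyphenyl)-3-(hydroxymethyl)-2,3-dihydro-1,4-benzodioxin-6-yl]prop-2-enoic acid | COc1cc([C@H]2Oc3ccc(/C=C/C(=O)O)cc3O[C@@H]2CO)ccc1O | target

**Count**
Total step count: 9. Longest linear sequence: 8 steps (steps 2–9, from 3 and 4 to 19); step 1 is a one-step branch.

**Steps most likely to fail**

Step 7 (ring closure). The alkoxide may add to, or transfer hydride to, the formyl group of a second molecule, or expel the aryloxide from the neighbouring carbon to form an oxirane, faster than it attacks the C–F carbon. Fallback: close the ring one step earlier, on nitrile 10, where the cyano group para to fluorine is the activator and no electrophilic carbonyl is present. Treating 10 with NaH in THF–DMF should give (2R,3R)-2-[3-methoxy-4-(methoxymethoxy)phenyl]-3-{[(triisopropylsilyl)oxy]methyl}-2,3-dihydro-1,4-benzodioxine-6-carbonitrile F1. DIBAL-H in CH2Cl2 at −78 °C should then reduce F1 to its N-(diisobutylaluminio) aldimine F2, which on aqueous work-up gives aldehyde 15, where the route is rejoined.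

Step 2 (ether formation on the chloroacetyl imide). The phenoxide or carbonate may attack the imide carbonyl with loss of the auxiliary, or the base may cause self-condensation of the α-chloro imide. Fallback: build the ether on a simple ester and attach the auxiliary afterwards. Starting from 3, alkylation with tert-butyl bromoacetate (K2CO3, acetone) should give tert-butyl 2-(5-cyano-2-fluorophenoxy)acetate F3, and TFA in CH2Cl2 should free 2-(5-cyano-2-fluorophenoxy)acetic acid F4. Pivaloyl chloride and Et3N in THF at −20 °C should convert F4 into 2-(5-cyano-2-fluorophenoxy)acetic pivalic anhydride F5, which with (S)-4-benzyl-1,3-oxazolidin-2-one and LiCl should give imide 5, where the route is rejoined.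

Step 9 (global deprotection). Hydrolysis of the hindered silyl ether may be slow, which forces long exposure to strong acid; the C2–O1 bond beside the liberated phenol can then ionise, with ring opening or epimerisation at C2. Fallback: take the two groups off in separate, orthogonal operations. Starting from 18, TBAF in THF should remove the silyl group and give (E)-3-[(2R,3R)-3-(hydroxymethyl)-2-[3-methoxy-4-(methoxymethoxy)phenyl]-2,3-dihydro-1,4-benzodioxin-6-yl]prop-2-enoic acid F6. The aryl MOM acetal alone should then fall to brief treatment with dilute HCl in aqueous THF at room temperature, giving 19.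

**Further compounds**
F1 | step 7 | (2R,3R)-2-[3-methoxy-4-(methoxymethoxy)phenyl]-3-{[(triisopropylsilyl)oxy]methyl}-2,3-dihydro-1,4-benzodioxine-6-carbonitrile | COCOc1ccc([C@H]2Oc3ccc(C#N)cc3O[C@@H]2CO[Si](C(C)C)(C(C)C)C(C)C)cc1OC
F2 | step 7 | N-(diisobutylaluminio) aldimine of F1 | COCOc1ccc([C@H]2Oc3ccc(C=N[Al](CC(C)C)CC(C)C)cc3O[C@@H]2CO[Si](C(C)C)(C(C)C)C(C)C)cc1OC
F3 | step 2 | tert-butyl 2-(5-cyano-2-fluorophenoxy)acetate | CC(C)(C)OC(=O)COc1cc(C#N)ccc1F
F4 | step 2 | 2-(5-cyano-2-fluorophenoxy)acetic acid | OC(=O)COc1cc(C#N)ccc1F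
F5 | step 2 | 2-(5-cyano-2-fluorophenoxy)acetic pivalic anhydride | CC(C)(C)C(=O)OC(=O)COc1cc(C#N)ccc1F
F6 | step 9 | (E)-3-[(2R,3R)-3-(hydroxymethyl)-2-[3-methoxy-4-(methoxymethoxy)phenyl]-2,3-dihydro-1,4-benzodioxin-6-yl]prop-2-enoic acid | COCOc1ccc([C@H]2Oc3ccc(/C=C/C(=O)O)cc3O[C@@H]2CO)cc1OC
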